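The three identical 4-hydroxyphenyl rings are built, not bought. Each is disconnected across C-2–C-3 and C-4–C-5, so that C-3 and the oxygenated C-4 derive from 1,1-dimethoxyethene and C-5, C-6, C-1 and C-2 from a 2-pyrone carrying the propenamide chain at its C-5. The feature exploited is the 1,4 relationship between the side chain (ring C-1) and the oxygen (ring C-4), with no other ring substituent. One threefold cycloaddition, CO2 loss and methanol elimination forms six C–C bonds and all three arenes. Its precursor is spermidine triacylated with (E)-3-(2-oxo-2H-pyran-5-yl)acryloyl groups, made by triacryloylation and a triple Heck coupling.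

Key step: step 3

Assumption: 5-bromo-2H-pyran-2-one (4) is taken as a purchasable reagent. Steps 1 to 3 each consume three molecules of their second reactant: one stands on the Reactants line and the other two are entered, written together, under the reagents that add atoms. The threefold reactions are written as single events, so partly reacted species are not numbered and intermediates 7, 8 and 10 are drawn with all three arms at the same stage.

Step 1
Reactants: 1 spermidine; 2 acryloyl chloride
Product: 3 N1,N5,N10-triacryloylspermidine
Conditions: 2 (slight excess over three equivalents), K2CO3, CH2Cl2/H2O, 0 °C, BHT (trace); 1 added slowly to 2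
Reagents that add atoms: acryloyl chloride, the second and third molecule of 2, C=CC(Cl)=O.C=CC(Cl)=O
Why: Schotten–Baumann N-acylation, in which three molecules of the acid chloride should acylate the three nitrogen atoms of 1 at 0 °C much faster than any amine can add to an acrylamide in aza-Michael fashion, while the radical inhibitor keeps the triacrylamide from polymerising.

Step 2
Reactants: 3 N1,N5,N10-triacryloylspermidine; 4 5-bromo-2H-pyran-2-one
Product: 5 N1,N5,N10-tris[(E)-3-(2-oxo-2H-pyran-5-yl)acryloyl]spermidine
Conditions: 4 (slight excess over three equivalents), Pd(OAc)2 (cat.), P(o-tol)3, n-Bu4NCl, NaHCO3, DMF, 80 °C, BHT (trace)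
Reagents that add atoms: 5-bromo-2H-pyran-2-one, the second and third molecule of 4, O=C1C=CC(Br)=CO1.O=C1C=CC(Br)=CO1
Why: Threefold Mizoroki–Heck coupling, in which oxidative addition of the pyrone C-5–Br bond to zerovalent palladium, syn insertion into each terminal acrylamide and syn β-hydride elimination should give the E alkenes, the weak non-nucleophilic base NaHCO3 sparing the pyrone lactones.

Step 3
Reactants: 5 N1,N5,N10-tris[(E)-3-(2-oxo-2H-pyran-5-yl)acryloyl]spermidine; 6 1,1-dimethoxyethene
Product: 9 N1,N5,N10-tris[(E)-4-methoxycinnamoyl]spermidine, via tris(oxabicyclooctenone) cycloadduct 7 (not isolated), via tris(4,4-dimethoxycyclohexadiene) 8 (not isolated)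
Conditions: 6 (excess over three equivalents), 1,4-dioxane, sealed tube, 120 °C
Reagents that add atoms: 1,1-dimethoxyethene, the second and third molecule of 6, C=C(OC)OC.C=C(OC)OC
Why: Each pyrone ring serves as the electron-poor diene (C-3 to C-6) in an inverse-electron-demand Diels–Alder reaction with one molecule of the electron-rich ketene acetal 6, the bridged lactone of 7 then expels CO2 by a retro-[4+2] reaction and the 4,4-dimethoxycyclohexadiene of 8 aromatises by eliminating methanol. The closest known reaction type is the benzannulation of 2-pyrones that carry an acceptor at C-5 (coumalate esters) with ketene acetals or enol ethers to give para-alkoxy arenes. Each of the three benzene rings is closed by an intermolecular [4+2] cycloaddition that forms two C–C bonds, pyrone C-6 to the CH2 of 6 and pyrone C-3 to the acetal carbon, the three arms reacting independently. No stereocentre has to be set, since the bridgehead centres of 7 form without control and vanish on decarboxylation while the E alkenes of the side chains are spectators. The step needs para regioselectivity, secured because pyrone C-6 is the electrophilic terminus of both the lactone dienoate and the 5-propenamide acceptor, so the nucleophilic CH2 of 6 bonds there and the oxygen-bearing carbon is delivered to C-3, para to the chain at C-5. It also needs chemoselectivity for the ring diene over the side-chain alkenes and the amide N–H groups, secured by the locked s-cis geometry of the pyrone and by the weak electrophilicity and acidity of the amides under neutral, acid-free conditions.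

Step 4
Reactants: 9 N1,N5,N10-tris[(E)-4-methoxycinnamoyl]spermidine
Product: 11 N1,N5,N10-tri-(E)-p-coumaroylspermidine, via tris(aryloxydibromoborane) 10 (not isolated)
Conditions: BBr3 (excess), CH2Cl2, −78 to 0 °C, dark; then H2O
Reagents that add atoms: none
Why: Lewis-acid cleavage of aryl methyl ethers, in which BBr3 binds each ether oxygen, bromide removes the methyl group by SN2 attack and water hydrolyses the aryloxyboranes of 10, while the amides only complex BBr3 reversibly (hence the excess) and the E alkenes should survive the cold, dark conditions.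

Compound list
1 | spermidine, N-(3-aminopropyl)butane-1,4-diamine | NCCCCNCCCN | starting material
2 | acryloyl chloride | C=CC(Cl)=O | starting material
3 | N1,N5,N10-triacryloylspermidine | C=CC(=O)NCCCCN(CCCNC(=O)C=C)C(=O)C=C | intermediate
4 | 5-bromo-2H-pyran-2-one | O=C1C=CC(Br)=CO1 | starting material
5 | N1,N5,N10-tris[(E)-3-(2-oxo-2H-pyran-5-yl)acryloyl]spermidine, all three alkenes E | O=C(/C=C/C1=COC(=O)C=C1)NCCCCN(CCCNC(=O)/C=C/C1=COC(=O)C=C1)C(=O)/C=C/C1=COC(=O)C=C1 | intermediate
6 | 1,1-dimethoxyethene | C=C(OC)OC | starting material
7 | N1,N5,N10-tris[(E)-3-(8,8-dimethoxy-3-oxo-2-oxabicyclo[2.2.2]oct-5-en-6-yl)acryloyl]spermidine, alkenes E, bridgehead centres uncontrolled (mixture of diastereomers), not isolated | O=C(/C=C/C1=CC2C(=O)OC1CC2(OC)OC)NCCCCN(CCCNC(=O)/C=C/C1=CC2C(=O)OC1CC2(OC)OC)C(=O)/C=C/C1=CC2C(=O)OC1CC2(OC)OC | intermediate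
8 | N1,N5,N10-tris[(E)-3-(4,4-dimethoxycyclohexa-1,5-dien-1-yl)acryloyl]spermidine, alkenes E, not isolated | O=C(/C=C/C1=CCC(OC)(OC)C=C1)NCCCCN(CCCNC(=O)/C=C/C1=CCC(OC)(OC)C=C1)C(=O)/C=C/C1=CCC(OC)(OC)C=C1 | intermediate
9 | N1,N5,N10-tris[(E)-4-methoxycinnamoyl]spermidine | O=C(/C=C/c1ccc(OC)cc1)NCCCCN(CCCNC(=O)/C=C/c1ccc(OC)cc1)C(=O)/C=C/c1ccc(OC)cc1 | intermediate
10 | N1,N5,N10-tris[(E)-4-(dibromoboryloxy)cinnamoyl]spermidine, not isolated | O=C(/C=C/c1ccc(OB(Br)Br)cc1)NCCCCN(CCCNC(=O)/C=C/c1ccc(OB(Br)Br)cc1)C(=O)/C=C/c1ccc(OB(Br)Br)cc1 | intermediate
11 | N1,N5,N10-tri-(E)-p-coumaroylspermidine | O=C(/C=C/c1ccc(O)cc1)NCCCCN(CCCNC(=O)/C=C/c1ccc(O)cc1)C(=O)/C=C/c1ccc(O)cc1 | target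

Total step count: 4
Longest linear sequence: 4 steps (1 to 3 to 5 to 9 to 11)

Steps most likely to fail

1. Step 3. The cycloaddition may stall because a propenamide at C-5 lowers the pyrone LUMO less than an ester does. At the temperature then needed, the ketene acetal may oligomerise or add to the amide N–H groups, leaving arms unreacted. The fallback moves the benzannulation to the monomer stage, where an ester activates the pyrone and no N–H is present. It sets out from 4. Heck coupling of 4 with methyl acrylate (Pd(OAc)2, P(o-tol)3, NaHCO3, DMF) should give methyl (E)-3-(2-oxo-2H-pyran-5-yl)acrylate F1. Heating F1 with 6 in toluene should pass through methyl (E)-3-(8,8-dimethoxy-3-oxo-2-oxabicyclo[2.2.2]oct-5-en-6-yl)acrylate F2 and methyl (E)-3-(4,4-dimethoxycyclohexa-1,5-dien-1-yl)acrylate F3, neither isolated, to methyl (E)-4-methoxycinnamate F4. LiOH in THF/H2O should then give (E)-4-methoxycinnamic acid F5, and (COCl)2 with catalytic DMF in CH2Cl2 should give (E)-4-methoxycinnamoyl chloride F6. Acylation of 1 with three equivalents of F6 (K2CO3, CH2Cl2/H2O, 0 °C) should give 9, where the route is rejoined.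

2. Step 2. The threefold coupling may stop at mono- and di-coupled material, the bromopyrone may be degraded by base or nucleophiles on prolonged heating, and the triacrylamide may cross-link thermally. The fallback performs a single Heck coupling on a simple acrylate and forms the amides afterwards. It sets out from 4. Coupling of 4 with tert-butyl acrylate under the same Pd(OAc)2 conditions should give tert-butyl (E)-3-(2-oxo-2H-pyran-5-yl)acrylate F7. CF3CO2H in CH2Cl2 should release (E)-3-(2-oxo-2H-pyran-5-yl)acrylic acid F8 without base touching the lactone. (COCl)2 with catalytic DMF should give (E)-3-(2-oxo-2H-pyran-5-yl)acryloyl chloride F9, by analogy with the conversion of coumalic acid into its chloride. Slow addition of 1 to an excess over three equivalents of F9 (NaHCO3, CH2Cl2/H2O, 0 °C) should give 5, where the route is rejoined. Keeping F9 in excess means no free amine accumulates to attack the pyrone rings, which react far more slowly than the acid chloride.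

3. Step 4. Ether cleavage may stay incomplete because the three amide carbonyls sequester BBr3 and the boron complexes precipitate. HBr released on quenching may also add to, or isomerise, the electron-rich alkenes. The fallback replaces Lewis-acid cleavage by nucleophilic dealkylation and sets out from 9. C12H25SNa (from 1-dodecanethiol and NaOH) in NMP at 130 °C should remove the three methyl groups by SN2 attack, giving the trisodium triphenoxide of the target F10 (not isolated). Thiolate addition to the cinnamamides is reversible and is disfavoured once the phenoxides form. Acidification with aqueous HCl should give 11, the target.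

Further compounds
F1 | step 3 | methyl (E)-3-(2-oxo-2H-pyran-5-yl)acrylate | COC(=O)/C=C/C1=COC(=O)C=C1
F2 | step 3 | methyl (E)-3-(8,8-dimethoxy-3-oxo-2-oxabicyclo[2.2.2]oct-5-en-6-yl)acrylate, not isolated | COC(=O)/C=C/C1=CC2C(=O)OC1CC2(OC)OC
F3 | step 3 | methyl (E)-3-(4,4-dimethoxycyclohexa-1,5-dien-1-yl)acrylate, not isolated | COC(=O)/C=C/C1=CCC(OC)(OC)C=C1
F4 | step 3 | methyl (E)-4-methoxycinnamate | COC(=O)/C=C/c1ccc(OC)cc1
F5 | step 3 | (E)-4-methoxycinnamic acid | OC(=O)/C=C/c1ccc(OC)cc1
F6 | step 3 | (E)-4-methoxycinnamoyl chloride | ClC(=O)/C=C/c1ccc(OC)cc1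
F7 | step 2 | tert-butyl (E)-3-(2-oxo-2H-pyran-5-yl)acrylate | CC(C)(C)OC(=O)/C=C/C1=COC(=O)C=C1
F8 | step 2 | (E)-3-(2-oxo-2H-pyran-5-yl)acrylic acid | OC(=O)/C=C/C1=COC(=O)C=C1
F9 | step 2 | (E)-3-(2-oxo-2H-pyran-5-yl)acryloyl chloride | ClC(=O)/C=C/C1=COC(=O)C=C1
F10 | step 4 | trisodium triphenoxide of N1,N5,N10-tri-(E)-p-coumaroylspermidine, not isolated | O=C(/C=C/c1ccc([O-])cc1)NCCCCN(CCCNC(=O)/C=C/c1ccc([O-])cc1)C(=O)/C=C/c1ccc([O-])cc1.[Na+].[Na+].[Na+]
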